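**Plan**

Numbering used throughout: C1 (aryl A = 3-hydroxy-4,5-dimethoxyphenyl), O2, C3, C3a, C4 (aryl B = 3,4,5-trimethoxyphenyl), O5, C6, C6a.
Retrosynthetic cuts, in order: C4–aryl B (aryl addition to a bicyclic oxocarbenium ion); C4–O5 (lactol, with C4 coming from a vinyl group on C3a and C6 from an ester on C6a); then O2–C1 and C3a–C6a together.
Enabling feature: ring C1–O2–C3–C3a–C6a is the sum of a three-atom O2–C3–C3a unit (an alkoxide on a π-allyl group, from vinylethylene carbonate) and the two-atom C1=C6a unit of an arylidene malonate; the vinyl group left on C3a is C4 in latent form.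
Forward order: acceptor (2 steps), ring C1–O2–C3–C3a–C6a by palladium-catalysed decarboxylative (3+2) cycloaddition, mono-ester, alcohol, oxidative cleavage that closes ring C3a–C4–O5–C6–C6a as a lactol, arylation at C4, debenzylation.
Stereochemistry: C3a and C1 from the chiral phosphoramidite–palladium catalyst (aryl A trans to vinyl); C6a by equilibration of the ester trans to aryl A, then locked by the cis-fused lactol; C4 by convex-face attack on the bicyclic oxocarbenium ion.

Key step: step 3

Assumption: the sense of induction of the phosphoramidite in step 3 cannot be assigned in advance; the ligand antipode written there stands for whichever antipode a pilot run shows to give the required enantiomer.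
Remark: the descriptor at the aryl-bearing carbon is R in the geminal diester and S in all later compounds only because the CIP priorities change; the spatial arrangement is the same.

Step 1
Reactants: 1 3-hydroxy-4,5-dimethoxybenzaldehyde
Product: 2 3-(benzyloxy)-4,5-dimethoxybenzaldehyde
Conditions: BnBr, K2CO3, DMF, 23 °C
Reagents that add atoms: benzyl bromide, BrCc1ccccc1
Why: Williamson etherification of the phenoxide with benzyl bromide masks the acidic phenol for the basic, hydride and organometallic steps that follow and is removed last by hydrogenolysis.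

Step 2
Reactants: 2 3-(benzyloxy)-4,5-dimethoxybenzaldehyde; 3 dimethyl malonate
Product: 4 dimethyl 2-[3-(benzyloxy)-4,5-dimethoxybenzylidene]malonate
Conditions: piperidine (cat.), AcOH (cat.), toluene, reflux, azeotropic removal of water
Reagents that add atoms: none
Why: Knoevenagel condensation under piperidinium acetate catalysis is driven by water removal, and the two identical ester groups leave no alkene geometry to control.

Step 3
Reactants: 4 dimethyl 2-[3-(benzyloxy)-4,5-dimethoxybenzylidene]malonate; 5 4-vinyl-1,3-dioxolan-2-one (racemic)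
Product: 6 dimethyl (2R,4R)-2-[3-(benzyloxy)-4,5-dimethoxyphenyl]-4-vinyltetrahydrofuran-3,3-dicarboxylate (aryl and vinyl trans)
Conditions: Pd2(dba)3·CHCl3 (2.5 mol %), (Sa,R,R)-BINOL N,N-bis(1-phenylethyl)phosphoramidite (10 mol %), THF, 40 °C
Reagents that add atoms: none
Why: Zerovalent palladium adds oxidatively to the allylic C–O bond of 5 and CO2 departs, which leaves a cationic π-allylpalladium unit carrying a free alkoxide; the alkoxide adds reversibly to the benzylidene carbon of 4 (oxa-Michael addition, bond O2–C1) and the malonate anion thus formed alkylates the substituted allyl terminus (bond C6a–C3a) with release of the catalyst. The closest known reaction is the palladium-catalysed decarboxylative (3+2) cycloaddition of vinylethylene carbonates and vinyl oxiranes with doubly activated alkenes to 4-vinyltetrahydrofurans, applied here to an arylidene malonate. Ring C1–O2–C3–C3a–C6a closes in the C–C bond-forming event as a 5-exo attack on the π-allyl unit, which is preferred over 7-endo attack at the unsubstituted terminus. C3a (C4 of 6) is controlled by the phosphoramidite ligand, which selects one face of the π-allyl complex; both enantiomers of racemic 5 converge because the diastereomeric π-allyl complexes interconvert by π–σ–π isomerisation before ring closure. C1 (C2 of 6) is formed in the reversible oxa-Michael step, so its two epimers equilibrate and the ratio is decided in the ring closure (Curtin–Hammett), where the transition state with the aryl group trans to the developing vinyl group should be the less hindered one. The step needs branched regioselectivity, 2,4-trans diastereoselectivity and enantioselectivity: the first follows from ring size, the other two from the ligand acting on equilibrating intermediates, and the geminal diester both activates the alkene and leaves C6a without configuration at this stage.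

Step 4
Reactants: 6 dimethyl (2R,4R)-2-[3-(benzyloxy)-4,5-dimethoxyphenyl]-4-vinyltetrahydrofuran-3,3-dicarboxylate
Product: 8 methyl (2S,3S,4R)-2-[3-(benzyloxy)-4,5-dimethoxyphenyl]-4-vinyltetrahydrofuran-3-carboxylate (ester trans to aryl and cis to vinyl), via the (2S,3R,4R) epimer 7 (not isolated)
Conditions: NaCl, H2O, DMSO, 150 °C; then NaOMe (cat.), MeOH, 23 °C
Reagents that add atoms: none
Why: Krapcho dealkoxycarbonylation (chloride SN2 attack on an ester methyl group, loss of CO2, protonation) removes one ester, and catalytic methoxide then equilibrates the enolisable C3 centre, which should settle with the ester trans to the bulkier aryl neighbour and cis to vinyl (thermodynamic control), ring opening by β-elimination of O1 being the disfavoured reverse of a 5-endo-trig closure.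

Step 5
Reactants: 8 methyl (2S,3S,4R)-2-[3-(benzyloxy)-4,5-dimethoxyphenyl]-4-vinyltetrahydrofuran-3-carboxylate
Product: 9 [(2S,3R,4R)-2-[3-(benzyloxy)-4,5-dimethoxyphenyl]-4-vinyltetrahydrofuran-3-yl]methanol
Conditions: LiAlH4, THF, 0 °C
Reagents that add atoms: none
Why: Hydride reduction of the ester to the primary alcohol is fast at 0 °C, leaves the ethers and the alkene untouched and does not disturb the configuration set in step 4.

Step 6
Reactants: 9 [(2S,3R,4R)-2-[3-(benzyloxy)-4,5-dimethoxyphenyl]-4-vinyltetrahydrofuran-3-yl]methanol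
Product: 12 (3aR,4S,6aR)-4-[3-(benzyloxy)-4,5-dimethoxyphenyl]tetrahydro-1H,3H-furo[3,4-c]furan-1-ol (both anomers), via the ozonide 10 (not isolated), via the hydroxy aldehyde 11 (not isolated)
Conditions: O3, CH2Cl2, −78 °C (Sudan Red 7B end point); then PPh3, −78 → 23 °C
Reagents that add atoms: ozone, [O-][O+]=O
Why: Ozonolysis cleaves the terminal alkene far faster than it attacks the alkoxyarenes at −78 °C, and after reduction of the ozonide the aldehyde is trapped at once by the cis hydroxymethyl group as the cis-fused five-membered lactol, which protects the enolisable C3a centre.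

Step 7
Reactants: 12 (3aR,4S,6aR)-4-[3-(benzyloxy)-4,5-dimethoxyphenyl]tetrahydro-1H,3H-furo[3,4-c]furan-1-ol
Product: 13 (3aR,4S,6aR)-1-(benzenesulfonyl)-4-[3-(benzyloxy)-4,5-dimethoxyphenyl]tetrahydro-1H,3H-furo[3,4-c]furan (both anomers)
Conditions: PhSO2H, CaCl2, CH2Cl2, 23 °C
Reagents that add atoms: benzenesulfinic acid, O=S(O)c1ccccc1
Why: Acid-mediated lactol exchange (ionisation to the oxocarbenium ion, capture by sulfinate through sulfur, CaCl2 binding the water) is the standard way to 2-sulfonyl cyclic ethers, and the anomeric configuration is of no consequence.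

Step 8
Reactants: 14 5-bromo-1,2,3-trimethoxybenzene
Product: 15 (3,4,5-trimethoxyphenyl)magnesium bromide
Conditions: Mg turnings, I2 (cat.), THF, reflux
Reagents that add atoms: magnesium, [Mg]
Why: Grignard formation by magnesium insertion into the aryl bromide is routine for methoxy-substituted bromoarenes.

Step 9
Reactants: 13 (3aR,4S,6aR)-1-(benzenesulfonyl)-4-[3-(benzyloxy)-4,5-dimethoxyphenyl]tetrahydro-1H,3H-furo[3,4-c]furan; 15 (3,4,5-trimethoxyphenyl)magnesium bromide
Product: 17 (1S,3aR,4S,6aR)-1-[3-(benzyloxy)-4,5-dimethoxyphenyl]-4-(3,4,5-trimethoxyphenyl)tetrahydro-1H,3H-furo[3,4-c]furan, via (3,4,5-trimethoxyphenyl)zinc bromide 16 (not isolated)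
Conditions: 15, ZnBr2, THF, 23 °C; then 13, THF, 23 °C
Reagents that add atoms: none
Why: Substitution of a 2-sulfonyl cyclic ether by an arylzinc reagent proceeds through the oxocarbenium ion that the zinc and magnesium halides release from the sulfone, and the weakly basic aryl donor should attack the convex face of the cis-fused bicycle, which sets C4 with aryl B exo (cis to H3a).

Step 10
Reactants: 17 (1S,3aR,4S,6aR)-1-[3-(benzyloxy)-4,5-dimethoxyphenyl]-4-(3,4,5-trimethoxyphenyl)tetrahydro-1H,3H-furo[3,4-c]furan
Product: 18 5-[(1S,3aR,4S,6aR)-4-(3,4,5-trimethoxyphenyl)tetrahydro-1H,3H-furo[3,4-c]furan-1-yl]-2,3-dimethoxyphenol (target)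
Conditions: H2 (1 atm), Pd/C, EtOAc, 23 °C
Reagents that add atoms: none
Why: Catalytic hydrogenolysis of the aryl benzyl ether over palladium on carbon in a neutral aprotic solvent should be much faster than cleavage of the ring benzylic C–O bonds, which carry no free para-hydroxyl group, and no stereocenter is involved.

**Compound list**

1 | 3-hydroxy-4,5-dimethoxybenzaldehyde | COc1cc(C=O)cc(O)c1OC | starting material
2 | 3-(benzyloxy)-4,5-dimethoxybenzaldehyde | COc1cc(C=O)cc(OCc2ccccc2)c1OC | intermediate
3 | dimethyl malonate | COC(=O)CC(=O)OC | starting material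
4 | dimethyl 2-[3-(benzyloxy)-4,5-dimethoxybenzylidene]malonate | COC(=O)C(=Cc1cc(OC)c(OC)c(OCc2ccccc2)c1)C(=O)OC | intermediate
5 | 4-vinyl-1,3-dioxolan-2-one (vinylethylene carbonate), racemic | C=CC1COC(=O)O1 | starting material
6 | dimethyl (2R,4R)-2-[3-(benzyloxy)-4,5-dimethoxyphenyl]-4-vinyltetrahydrofuran-3,3-dicarboxylate | COc1cc([C@H]2OC[C@H](C=C)C2(C(=O)OC)C(=O)OC)cc(OCc2ccccc2)c1OC | intermediate
7 | methyl (2S,3R,4R)-2-[3-(benzyloxy)-4,5-dimethoxyphenyl]-4-vinyltetrahydrofuran-3-carboxylate (ester cis to aryl) | COc1cc([C@H]2OC[C@H](C=C)[C@H]2C(=O)OC)cc(OCc2ccccc2)c1OC | intermediate (not isolated)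
8 | methyl (2S,3S,4R)-2-[3-(benzyloxy)-4,5-dimethoxyphenyl]-4-vinyltetrahydrofuran-3-carboxylate (ester trans to aryl, cis to vinyl) | COc1cc([C@H]2OC[C@H](C=C)[C@@H]2C(=O)OC)cc(OCc2ccccc2)c1OC | intermediate
9 | [(2S,3R,4R)-2-[3-(benzyloxy)-4,5-dimethoxyphenyl]-4-vinyltetrahydrofuran-3-yl]methanol | COc1cc([C@H]2OC[C@H](C=C)[C@@H]2CO)cc(OCc2ccccc2)c1OC | intermediate
10 | [(2S,3R,4R)-2-[3-(benzyloxy)-4,5-dimethoxyphenyl]-4-(1,2,4-trioxolan-3-yl)tetrahydrofuran-3-yl]methanol (ozonide, epimers at the trioxolane carbon) | COc1cc([C@H]2OC[C@H](C3OCOO3)[C@@H]2CO)cc(OCc2ccccc2)c1OC | intermediate (not isolated)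
11 | (3R,4R,5S)-5-[3-(benzyloxy)-4,5-dimethoxyphenyl]-4-(hydroxymethyl)tetrahydrofuran-3-carbaldehyde | COc1cc([C@H]2OC[C@H](C=O)[C@@H]2CO)cc(OCc2ccccc2)c1OC | intermediate (not isolated)
12 | (3aR,4S,6aR)-4-[3-(benzyloxy)-4,5-dimethoxyphenyl]tetrahydro-1H,3H-furo[3,4-c]furan-1-ol (both anomers) | COc1cc([C@H]2OC[C@H]3[C@@H]2COC3O)cc(OCc2ccccc2)c1OC | intermediate
13 | (3aR,4S,6aR)-1-(benzenesulfonyl)-4-[3-(benzyloxy)-4,5-dimethoxyphenyl]tetrahydro-1H,3H-furo[3,4-c]furan (both anomers) | COc1cc([C@H]2OC[C@H]3[C@@H]2COC3S(=O)(=O)c2ccccc2)cc(OCc2ccccc2)c1OC | intermediate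
14 | 5-bromo-1,2,3-trimethoxybenzene | COc1cc(Br)cc(OC)c1OC | starting material
15 | (3,4,5-trimethoxyphenyl)magnesium bromide | COc1cc([Mg]Br)cc(OC)c1OC | intermediate
16 | (3,4,5-trimethoxyphenyl)zinc bromide | COc1cc([Zn]Br)cc(OC)c1OC | intermediate (not isolated)
17 | (1S,3aR,4S,6aR)-1-[3-(benzyloxy)-4,5-dimethoxyphenyl]-4-(3,4,5-trimethoxyphenyl)tetrahydro-1H,3H-furo[3,4-c]furan | COc1cc([C@H]2OC[C@H]3[C@@H]2CO[C@@H]3c2cc(OC)c(OC)c(OC)c2)cc(OCc2ccccc2)c1OC | intermediate
18 | 5-[(1S,3aR,4S,6aR)-4-(3,4,5-trimethoxyphenyl)tetrahydro-1H,3H-furo[3,4-c]furan-1-yl]-2,3-dimethoxyphenol | COc1cc([C@H]2OC[C@H]3[C@@H]2CO[C@@H]3c2cc(OC)c(OC)c(OC)c2)cc(O)c1OC | target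

**Step count**

Total: 10 steps. Longest linear sequence: 9 steps (steps 1–7, 9 and 10); step 8 is a one-step branch that supplies the aryl donor.

**Steps most likely to fail**

Step 3. The oxa-Michael addition to the only moderately electrophilic malonate may be too slow, so that the zwitterion decays by proton transfer or oligomerisation. The facial and 2,4-trans selectivity may also be insufficient. The fallback keeps the same two bonds but uses a much stronger acceptor; it sets out from 2 and returns at 8. Condensation of 2 with 2,2-dimethyl-1,3-dioxane-4,6-dione (piperidine cat., EtOH) should give 5-[3-(benzyloxy)-4,5-dimethoxybenzylidene]-2,2-dimethyl-1,3-dioxane-4,6-dione F1. Alkylidene dioxanediones of this kind are established partners for palladium π-allyl zwitterions. F1 with 5 under the catalyst of step 3 should give the spiro cycloadduct (1R,4R)-1-[3-(benzyloxy)-4,5-dimethoxyphenyl]-8,8-dimethyl-4-vinyl-2,7,9-trioxaspiro[4.5]decane-6,10-dione F2. NaOMe in MeOH should open the dioxanedione to the half-ester (2R,4R)-2-[3-(benzyloxy)-4,5-dimethoxyphenyl]-3-(methoxycarbonyl)-4-vinyltetrahydrofuran-3-carboxylic acid F3. Heating F3 in DMSO should decarboxylate it to the mixture of 7 and 8, which the methoxide stage of step 4 converts into 8.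

Step 4. The thermodynamic bias at C3 (ester trans to aryl against ester trans to vinyl) may be too small, or prolonged base treatment may erode material. The fallback replaces the simple equilibration by a lactone trap; it sets out from the unequilibrated mixture of 7 and 8 and returns at 12. Dihydroxylation of the vinyl group (OsO4 cat., N-methylmorpholine N-oxide, acetone–water) should give methyl (2S,4R)-2-[3-(benzyloxy)-4,5-dimethoxyphenyl]-4-(1,2-dihydroxyethyl)tetrahydrofuran-3-carboxylate F4 as an epimer mixture. With DBU in toluene at 80 °C the C3 centre epimerises, and only the epimer with the ester cis to the diol chain can lactonise. Both epimers should therefore be funnelled into the cis-fused lactone (3aR,6S,6aS)-6-[3-(benzyloxy)-4,5-dimethoxyphenyl]-3-(hydroxymethyl)tetrahydro-1H,3H-furo[3,4-c]furan-1-one F5. LiAlH4 reduction should give the triol 1-[(3R,4R,5S)-5-[3-(benzyloxy)-4,5-dimethoxyphenyl]-4-(hydroxymethyl)tetrahydrofuran-3-yl]ethane-1,2-diol F6. Cleavage of its vicinal diol with NaIO4 (THF–water) should give 11, which closes to 12.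

Step 9. Ionisation of the anomeric sulfone may be sluggish, elimination of sulfinate to the bicyclic enol ether may compete, or convex-face selectivity may be incomplete. The fallback forms the C4–aryl bond by carbonyl addition and the C4–O5 bond afterwards; it sets out from 12 (with 15) and returns at 17. An excess of 15 in THF should open the lactol through its aldehyde form and give the diol [(3R,4R,5S)-5-[3-(benzyloxy)-4,5-dimethoxyphenyl]-4-(hydroxymethyl)tetrahydrofuran-3-yl](3,4,5-trimethoxyphenyl)methanol F7 as a mixture of carbinol epimers. Brief treatment with camphorsulfonic acid (cat.) in CH2Cl2 at 0 °C should ionise the electron-rich benzylic alcohol, and the primary hydroxyl should close the ring on the less hindered exo face, so that both carbinol epimers converge on 17. Any endo-aryl epimer would be removed by chromatography.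

Further compounds
F1 | step 3 | 5-[3-(benzyloxy)-4,5-dimethoxybenzylidene]-2,2-dimethyl-1,3-dioxane-4,6-dione | COc1cc(C=C2C(=O)OC(C)(C)OC2=O)cc(OCc2ccccc2)c1OC
F2 | step 3 | (1R,4R)-1-[3-(benzyloxy)-4,5-dimethoxyphenyl]-8,8-dimethyl-4-vinyl-2,7,9-trioxaspiro[4.5]decane-6,10-dione | COc1cc([C@H]2OC[C@H](C=C)C23C(=O)OC(C)(C)OC3=O)cc(OCc2ccccc2)c1OC
F3 | step 3 | (2R,4R)-2-[3-(benzyloxy)-4,5-dimethoxyphenyl]-3-(methoxycarbonyl)-4-vinyltetrahydrofuran-3-carboxylic acid (C3 epimers) | COc1cc([C@H]2OC[C@H](C=C)C2(C(=O)O)C(=O)OC)cc(OCc2ccccc2)c1OC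
F4 | step 4 | methyl (2S,4R)-2-[3-(benzyloxy)-4,5-dimethoxyphenyl]-4-(1,2-dihydroxyethyl)tetrahydrofuran-3-carboxylate (C3 and carbinol epimers) | COc1cc([C@H]2OC[C@H](C(O)CO)C2C(=O)OC)cc(OCc2ccccc2)c1OC
F5 | step 4 | (3aR,6S,6aS)-6-[3-(benzyloxy)-4,5-dimethoxyphenyl]-3-(hydroxymethyl)tetrahydro-1H,3H-furo[3,4-c]furan-1-one (C3 epimers) | COc1cc([C@H]2OC[C@H]3[C@@H]2C(=O)OC3CO)cc(OCc2ccccc2)c1OC
F6 | step 4 | 1-[(3R,4R,5S)-5-[3-(benzyloxy)-4,5-dimethoxyphenyl]-4-(hydroxymethyl)tetrahydrofuran-3-yl]ethane-1,2-diol (carbinol epimers) | COc1cc([C@H]2OC[C@H](C(O)CO)[C@@H]2CO)cc(OCc2ccccc2)c1OC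
F7 | step 9 | [(3R,4R,5S)-5-[3-(benzyloxy)-4,5-dimethoxyphenyl]-4-(hydroxymethyl)tetrahydrofuran-3-yl](3,4,5-trimethoxyphenyl)methanol (carbinol epimers) | COc1cc([C@H]2OC[C@H](C(O)c3cc(OC)c(OC)c(OC)c3)[C@@H]2CO)cc(OCc2ccccc2)c1OC
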